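**Retrosynthetic overview** (icetexane numbering: C10 = O‑bearing quaternary carbon, C5 = ring‑fusion CH, C7 = hemiketal carbon, C20 = benzylic CH2, C8/C9 = ring carbons bearing C7/C20)
1. Target 22 ⇐ 21 by oxidative demethylation; the quinone is made last.
2. C5–H ⇐ oxygen‑directed hydrogenation of the C5=C6 alkene of bridged lactol 20, which sets 5R from 10S.
3. C7–C8 ⇐ aryllithium addition to the butenolide carbonyl of 18 (Parham type); this closes the pyran of the oxygen bridge and the seven‑membered ring B together.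
4. C10–C20 ⇐ intermolecular asymmetric vinylogous Michael addition of butenolide 4 to o‑quinone methide 15 (released from benzylic trimethylammonium salt 14); this sets C10.
5. 4 ⇐ 2,2‑dimethylcyclohexanone (ring A bought, butenolide by intramolecular Horner–Wadsworth–Emmons); 14 ⇐ 1,3‑dimethoxybenzene. Ring order: A → butenolide → (arene joined) → pyran + ring B → quinone.

Assumption: the SMILES is read as drawn, (5R,7S,10S), with H‑5 on the same face of ring A as the C10–O bond; small reagents that only deliver a few atoms are given by name and SMILES and carry no compound number.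

**Step 1**
Reactants: 1 2,2-dimethylcyclohexan-1-one
Product: 2 2-bromo-6,6-dimethylcyclohexan-1-one (racemic)
Conditions: Br2, AcOH, rt
Reagents that add atoms: bromine BrBr
Why: Acid‑catalysed α‑bromination through the only enol this ketone can form (the other α‑carbon is quaternary).

**Step 2**
Reactants: 2 2-bromo-6,6-dimethylcyclohexan-1-one
Product: 3 3,3-dimethyl-2-oxocyclohexyl 2-(diethoxyphosphoryl)acetate (racemic)
Conditions: (EtO)2P(O)CH2CO2H, KHCO3, DMF, rt
Reagents that add atoms: diethylphosphonoacetic acid OC(=O)CP(=O)(OCC)OCC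
Why: SN2 displacement of the activated α‑bromo ketone by the carboxylate puts the future lactone oxygen on C10 and brings in C6 and C7.

**Step 3**
Reactants: 3 3,3-dimethyl-2-oxocyclohexyl 2-(diethoxyphosphoryl)acetate
Product: 4 rac-4,4-dimethyl-5,6,7,7a-tetrahydro-1-benzofuran-2(4H)-one
Conditions: NaH, THF, 0 °C to rt
Reagents that add atoms: none
Why: Intramolecular Horner–Wadsworth–Emmons olefination forms C5=C6 in a five‑membered ring despite the hindered ketone; the racemic C7a–H centre is erased in step 10.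

**Step 4**
Reactants: 5 1,3-dimethoxybenzene
Product: 7 2-(2,6-dimethoxyphenyl)propan-2-ol, via aryllithium 6 (not isolated)
Conditions: n-BuLi, THF, 0 °C to rt; acetone, −78 °C to rt; H2O
Reagents that add atoms: acetone CC(C)=O
Why: Directed ortho‑lithiation between the two methoxy groups, then 1,2‑addition to acetone.

**Step 5**
Reactants: 7 2-(2,6-dimethoxyphenyl)propan-2-ol
Product: 8 1,3-dimethoxy-2-(propan-2-yl)benzene
Conditions: Et3SiH, CF3CO2H, CH2Cl2, 0 °C to rt
Reagents that add atoms: none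
Why: Ionic hydrogenation of the tertiary benzylic alcohol (cation formation, hydride transfer from silane).

**Step 6**
Reactants: 8 1,3-dimethoxy-2-(propan-2-yl)benzene
Product: 10 2,4-dimethoxy-3-(propan-2-yl)benzaldehyde, via iminium salt 9 (not isolated)
Conditions: POCl3, DMF, 0 to 80 °C; H2O
Reagents that add atoms: N,N-dimethylformamide CN(C)C=O; water O
Why: Vilsmeier–Haack formylation para to one methoxy and ortho to the other; the two activated positions are equivalent by symmetry, so regiochemistry is unambiguous.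

**Step 7**
Reactants: 10 2,4-dimethoxy-3-(propan-2-yl)benzaldehyde
Product: 12 2,4-dimethoxy-3-(propan-2-yl)phenol, via aryl formate 11 (not isolated)
Conditions: mCPBA, CH2Cl2, 0 °C to rt; K2CO3 (cat.), MeOH
Reagents that add atoms: 3-chloroperoxybenzoic acid OOC(=O)c1cccc(Cl)c1
Why: Baeyer–Villiger (Dakin‑type) oxidation with migration of the electron‑rich aryl group, then methanolysis of the formate.

**Step 8**
Reactants: 12 2,4-dimethoxy-3-(propan-2-yl)phenol
Product: 13 6-[(dimethylamino)methyl]-2,4-dimethoxy-3-(propan-2-yl)phenol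
Conditions: aq. Me2NH, aq. CH2O, EtOH, rt to 60 °C
Reagents that add atoms: formaldehyde C=O; dimethylamine CNC
Why: Phenolic Mannich reaction at the only free position ortho to OH (para is blocked), which places C20 on C9.

**Step 9**
Reactants: 13 6-[(dimethylamino)methyl]-2,4-dimethoxy-3-(propan-2-yl)phenol
Product: 14 1-[2-hydroxy-3,5-dimethoxy-4-(propan-2-yl)phenyl]-N,N,N-trimethylmethanaminium iodide
Conditions: MeI (excess), acetone, rt, dark; filter the precipitated salt
Reagents that add atoms: iodomethane CI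
Why: Menshutkin N‑methylation of the tertiary amine, which without added base leaves the hydrogen‑bonded phenol untouched and gives a storable salt that releases the quinone methide only once the phenol is deprotonated.

**Step 10**
Reactants: 4 rac-4,4-dimethyl-5,6,7,7a-tetrahydro-1-benzofuran-2(4H)-one; 14 1-[2-hydroxy-3,5-dimethoxy-4-(propan-2-yl)phenyl]-N,N,N-trimethylmethanaminium iodide
Product: 16 (7aS)-7a-{[2-hydroxy-3,5-dimethoxy-4-(propan-2-yl)phenyl]methyl}-4,4-dimethyl-5,6,7,7a-tetrahydro-1-benzofuran-2(4H)-one, via o-quinone methide 15 (not isolated)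
Conditions: quinine-derived squaramide 3-{[3,5-bis(trifluoromethyl)phenyl]amino}-4-{[(8α,9S)-6′-methoxycinchonan-9-yl]amino}cyclobut-3-ene-1,2-dione (10 mol %), powdered K2CO3, dry CHCl3, rt, slow N2 sweep
Reagents that add atoms: none
Why: Intermolecular vinylogous Michael addition: carbonate deprotonates the phenol of 14 and the phenolate–ammonium zwitterion expels trimethylamine to give 15 slowly and at low concentration, whose CH2 terminus is attacked by the planar furanolate of 4 through the γ‑carbon (the α‑carbon is shielded by the neighbouring gem‑dimethyl carbon) while the squaramide binds the acceptor carbonyl and exposes one furanolate face; the quinine‑derived catalyst is assigned to the (7aS) centre (C10, S) by analogy only, its quinidine pseudo‑enantiomer giving the antipode.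

**Step 11**
Reactants: 16 (7aS)-7a-{[2-hydroxy-3,5-dimethoxy-4-(propan-2-yl)phenyl]methyl}-4,4-dimethyl-5,6,7,7a-tetrahydro-1-benzofuran-2(4H)-one
Product: 17 (7aS)-4,4-dimethyl-7a-{[2,3,5-trimethoxy-4-(propan-2-yl)phenyl]methyl}-5,6,7,7a-tetrahydro-1-benzofuran-2(4H)-one
Conditions: MeI, K2CO3, DMF, rt
Reagents that add atoms: iodomethane CI
Why: Williamson O‑methylation of the phenoxide, which also removes any reversible oxa‑Michael closure onto the butenolide; the quaternary centre cannot epimerise.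

**Step 12**
Reactants: 17 (7aS)-4,4-dimethyl-7a-{[2,3,5-trimethoxy-4-(propan-2-yl)phenyl]methyl}-5,6,7,7a-tetrahydro-1-benzofuran-2(4H)-one
Product: 18 (7aS)-7a-{[2-iodo-3,5,6-trimethoxy-4-(propan-2-yl)phenyl]methyl}-4,4-dimethyl-5,6,7,7a-tetrahydro-1-benzofuran-2(4H)-one
Conditions: N-iodosuccinimide, CF3CO2H (cat.), MeCN, rt
Reagents that add atoms: N-iodosuccinimide O=C1CCC(=O)N1I
Why: Electrophilic aromatic iodination at the only remaining ring hydrogen (C8, ortho to one methoxy group and para to another); the electron‑poor butenolide alkene is inert.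

**Step 13**
Reactants: 18 (7aS)-7a-{[2-iodo-3,5,6-trimethoxy-4-(propan-2-yl)phenyl]methyl}-4,4-dimethyl-5,6,7,7a-tetrahydro-1-benzofuran-2(4H)-one
Product: 20 (7S,10S)-7,10-epoxy-7-hydroxy-11,12,14-trimethoxy-9(10→20)abeo-abieta-5,8,11,13-tetraene, via aryllithium 19 (not isolated)
Conditions: t-BuLi (2.1 equiv), THF, −100 to −40 °C; aq. NH4Cl
Reagents that add atoms: none
Why: Parham cyclisation: iodine–lithium exchange outruns carbonyl addition, and the C8 aryllithium adds 1,2 to the lactone carbonyl through a six‑membered ring (conjugate attack would need a quaternary carbon between two others); the bridge fixes C7 as S from 10S, and the lactol is the ring tautomer of the cis‑γ‑hydroxy enone.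

**Step 14**
Reactants: 20 (7S,10S)-7,10-epoxy-7-hydroxy-11,12,14-trimethoxy-9(10→20)abeo-abieta-5,8,11,13-tetraene
Product: 21 (5R,7S,10S)-7,10-epoxy-7-hydroxy-11,12,14-trimethoxy-9(10→20)abeo-abieta-8,11,13-triene
Conditions: [Ir(cod)(PCy3)(py)]PF6 (5 mol %), H2 (1 atm), CH2Cl2, rt
Reagents that add atoms: none
Why: Oxygen‑directed hydrogenation: the cationic iridium catalyst binds the C10 oxygen (bridge/lactol oxygens, or the tertiary hydroxyl of the open tautomer, which lie on the same face) and delivers both hydrogens to C5=C6 from that face, so H‑5 ends cis to the C10–O bond (5R).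

**Step 15**
Reactants: 21 (5R,7S,10S)-7,10-epoxy-7-hydroxy-11,12,14-trimethoxy-9(10→20)abeo-abieta-8,11,13-triene
Product: 22 (5R,7S,10S)-7,10-epoxy-7-hydroxy-12-methoxy-9(10→20)abeo-abieta-8,12-diene-11,14-dione
Conditions: (NH4)2Ce(NO3)6, MeCN/H2O, 0 °C
Reagents that add atoms: water O
Why: Oxidative demethylation of the para‑dimethoxy pair (C11/C14) gives the 2‑methoxy‑1,4‑benzoquinone without touching the stereocentres; the 10‑hydroxy‑7‑ketone is delivered as the closed hemiketal of the target.

**Compound list**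
1 | 2,2-dimethylcyclohexan-1-one | CC1(C)CCCCC1=O | starting material
2 | 2-bromo-6,6-dimethylcyclohexan-1-one (racemic) | CC1(C)CCCC(Br)C1=O | intermediate
3 | 3,3-dimethyl-2-oxocyclohexyl 2-(diethoxyphosphoryl)acetate (racemic) | CCOP(=O)(CC(=O)OC1CCCC(C)(C)C1=O)OCC | intermediate
4 | rac-4,4-dimethyl-5,6,7,7a-tetrahydro-1-benzofuran-2(4H)-one | CC1(C)CCCC2OC(=O)C=C12 | intermediate
5 | 1,3-dimethoxybenzene | COc1cccc(OC)c1 | starting material
6 | (2,6-dimethoxyphenyl)lithium | COc1cccc(OC)c1[Li] | intermediate (not isolated)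
7 | 2-(2,6-dimethoxyphenyl)propan-2-ol | COc1cccc(OC)c1C(C)(C)O | intermediate
8 | 1,3-dimethoxy-2-(propan-2-yl)benzene | COc1cccc(OC)c1C(C)C | intermediate
9 | N-{[2,4-dimethoxy-3-(propan-2-yl)phenyl]methylidene}-N-methylmethanaminium chloride | COc1ccc(C=[N+](C)C)c(OC)c1C(C)C.[Cl-] | intermediate (not isolated)
10 | 2,4-dimethoxy-3-(propan-2-yl)benzaldehyde | COc1ccc(C=O)c(OC)c1C(C)C | intermediate
11 | 2,4-dimethoxy-3-(propan-2-yl)phenyl formate | COc1ccc(OC=O)c(OC)c1C(C)C | intermediate (not isolated)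
12 | 2,4-dimethoxy-3-(propan-2-yl)phenol | COc1ccc(O)c(OC)c1C(C)C | intermediate
13 | 6-[(dimethylamino)methyl]-2,4-dimethoxy-3-(propan-2-yl)phenol | COc1cc(CN(C)C)c(O)c(OC)c1C(C)C | intermediate
14 | 1-[2-hydroxy-3,5-dimethoxy-4-(propan-2-yl)phenyl]-N,N,N-trimethylmethanaminium iodide | COc1cc(C[N+](C)(C)C)c(O)c(OC)c1C(C)C.[I-] | intermediate
15 | 2,4-dimethoxy-6-methylidene-3-(propan-2-yl)cyclohexa-2,4-dien-1-one (o-quinone methide) | C=C1C=C(OC)C(C(C)C)=C(OC)C1=O | intermediate (not isolated)
16 | (7aS)-7a-{[2-hydroxy-3,5-dimethoxy-4-(propan-2-yl)phenyl]methyl}-4,4-dimethyl-5,6,7,7a-tetrahydro-1-benzofuran-2(4H)-one | COc1cc(C[C@@]23CCCC(C)(C)C2=CC(=O)O3)c(O)c(OC)c1C(C)C | intermediate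
17 | (7aS)-4,4-dimethyl-7a-{[2,3,5-trimethoxy-4-(propan-2-yl)phenyl]methyl}-5,6,7,7a-tetrahydro-1-benzofuran-2(4H)-one | COc1cc(C[C@@]23CCCC(C)(C)C2=CC(=O)O3)c(OC)c(OC)c1C(C)C | intermediate
18 | (7aS)-7a-{[2-iodo-3,5,6-trimethoxy-4-(propan-2-yl)phenyl]methyl}-4,4-dimethyl-5,6,7,7a-tetrahydro-1-benzofuran-2(4H)-one | COc1c(I)c(C[C@@]23CCCC(C)(C)C2=CC(=O)O3)c(OC)c(OC)c1C(C)C | intermediate
19 | aryllithium from 18 (lithium in place of iodine at C8, otherwise as 18) | COc1c([Li])c(C[C@@]23CCCC(C)(C)C2=CC(=O)O3)c(OC)c(OC)c1C(C)C | intermediate (not isolated)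
20 | (7S,10S)-7,10-epoxy-7-hydroxy-11,12,14-trimethoxy-9(10→20)abeo-abieta-5,8,11,13-tetraene (oxygen-bridged lactol with C5=C6) | COc1c(C(C)C)c(OC)c2c(C[C@@]34CCCC(C)(C)C3=C[C@]2(O)O4)c1OC | intermediate
21 | (5R,7S,10S)-7,10-epoxy-7-hydroxy-11,12,14-trimethoxy-9(10→20)abeo-abieta-8,11,13-triene | COc1c(C(C)C)c(OC)c2c(C[C@@]34CCCC(C)(C)[C@H]3C[C@]2(O)O4)c1OC | intermediate
22 | (5R,7S,10S)-7,10-epoxy-7-hydroxy-12-methoxy-9(10→20)abeo-abieta-8,12-diene-11,14-dione | COC1=C(C(C)C)C(=O)C2=C(C[C@@]34CCCC(C)(C)[C@H]3C[C@]2(O)O4)C1=O | target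

**Totals**
Total step count: 15. Longest linear sequence: 12 steps (steps 4–15); the ring A branch (steps 1–3) joins at step 10.

**Steps most likely to fail**

Step 10 (enantioselectivity and γ‑selectivity of the vinylogous Michael addition; the liberated trimethylamine and the carbonate can drive a racemic background reaction; the sense of induction is assigned by analogy and must be confirmed on 16). Fallback: set out again from 4 and 14 and couple them without a chiral catalyst (Cs2CO3, MeCN, rt) to the racemic phenol F1. Acylate the phenol with (S)-naproxenoyl chloride (Et3N, DMAP, CH2Cl2), separate the two diastereomeric aryl esters by crystallisation or chromatography and keep the (7aS) naproxen ester F2. K2CO3 in MeOH cleaves the aryl ester and the route is rejoined at 16; resolution replaces catalyst control.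

Step 13 (competition of t-BuLi or of the aryllithium with the unsaturated lactone). Fallback: set out from 17 and reduce the butenolide with i-Bu2AlH (CH2Cl2, −78 to 0 °C) to the Z-ene-diol F3. Hydrogenate it with [Ir(cod)(PCy3)(py)]PF6 and H2, directed by the tertiary hydroxyl, to the saturated diol F4 (H‑5 cis to the C10 oxygen). Oxidative lactonisation (TEMPO, PhI(OAc)2) gives the trans‑fused lactone F5, and N-iodosuccinimide gives the iodo lactone F6. t-BuLi at −100 °C then cyclises onto a saturated lactone with no conjugate acceptor, and the route is rejoined directly at 21, by‑passing 20 and step 14.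

Step 14 (hindered alkene; wrong face if direction by oxygen fails). Fallback: set out from 20 and lock the bicycle as the bridged methyl ketal F7 (HC(OMe)3, MeOH, pyridinium 4-toluenesulfonate). Hydrogenate over Pd/C (H2, EtOAc); the arene blocks the endo face, so hydrogen adds from the exo, oxygen‑bridge face to give the saturated methyl ketal F8. Dilute HCl in aqueous THF hydrolyses the ketal and the route is rejoined at 21.

**Further compounds**
F1 | step 10 | racemic 7a-{[2-hydroxy-3,5-dimethoxy-4-(propan-2-yl)phenyl]methyl}-4,4-dimethyl-5,6,7,7a-tetrahydro-1-benzofuran-2(4H)-one | COc1cc(CC23CCCC(C)(C)C2=CC(=O)O3)c(O)c(OC)c1C(C)C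
F2 | step 10 | 2-{[(7aS)-4,4-dimethyl-2-oxo-4,5,6,7-tetrahydro-1-benzofuran-7a(2H)-yl]methyl}-4,6-dimethoxy-5-(propan-2-yl)phenyl (2S)-2-(6-methoxynaphthalen-2-yl)propanoate | COc1cc(C[C@@]23CCCC(C)(C)C2=CC(=O)O3)c(OC(=O)[C@@H](C)c2ccc3cc(OC)ccc3c2)c(OC)c1C(C)C
F3 | step 13 | (1S)-2-[(2Z)-2-hydroxyethylidene]-3,3-dimethyl-1-{[2,3,5-trimethoxy-4-(propan-2-yl)phenyl]methyl}cyclohexan-1-ol | COc1cc(C[C@@]2(O)CCCC(C)(C)/C2=C/CO)c(OC)c(OC)c1C(C)C
F4 | step 13 | (1S,2R)-2-(2-hydroxyethyl)-3,3-dimethyl-1-{[2,3,5-trimethoxy-4-(propan-2-yl)phenyl]methyl}cyclohexan-1-ol | COc1cc(C[C@@]2(O)CCCC(C)(C)[C@H]2CCO)c(OC)c(OC)c1C(C)C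
F5 | step 13 | (3aR,7aS)-4,4-dimethyl-7a-{[2,3,5-trimethoxy-4-(propan-2-yl)phenyl]methyl}hexahydro-1-benzofuran-2(3H)-one | COc1cc(C[C@@]23CCCC(C)(C)[C@H]2CC(=O)O3)c(OC)c(OC)c1C(C)C
F6 | step 13 | (3aR,7aS)-7a-{[2-iodo-3,5,6-trimethoxy-4-(propan-2-yl)phenyl]methyl}-4,4-dimethylhexahydro-1-benzofuran-2(3H)-one | COc1c(I)c(C[C@@]23CCCC(C)(C)[C@H]2CC(=O)O3)c(OC)c(OC)c1C(C)C
F7 | step 14 | (7S,10S)-7,10-epoxy-7,11,12,14-tetramethoxy-9(10→20)abeo-abieta-5,8,11,13-tetraene | COc1c(C(C)C)c(OC)c2c(C[C@@]34CCCC(C)(C)C3=C[C@]2(OC)O4)c1OC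
F8 | step 14 | (5R,7S,10S)-7,10-epoxy-7,11,12,14-tetramethoxy-9(10→20)abeo-abieta-8,11,13-triene | COc1c(C(C)C)c(OC)c2c(C[C@@]34CCCC(C)(C)[C@H]3C[C@]2(OC)O4)c1OC
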